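**Strategy**

Everything rests on taking the target back to commercial, achiral germacrone, which already holds the ten-membered carbocycle, both ring E-alkenes and the C7=C11 bond. The key step is a catalyst-controlled double epoxidation: a fructose-derived chiral dioxirane oxidises the two trisubstituted in-ring alkenes C1=C10 and C4=C5 on their exposed outer faces, closing both oxirane rings and fixing C1, C10, C4 and C5 at once, while the C8 ketone shields the conjugated, tetrasubstituted C7=C11 bond. Its precursor is germacrone itself, unprotected. The four oxygens around C7=C11 (C6, C8, C12, C13) then follow pairwise, each pair by 1,4-dehydration of an allylic alcohol and singlet-oxygen cycloaddition.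

Key step: step 1

Numbering: germacrane numbering throughout; C12 is the C11 substituent cis to C6 and C13 the one cis to C8.

Assumption: the diepoxide keeps germacrone's crossed ring conformation with both ring methyls (C14, C15) on the β-face, so oxygen reagents reach C6 and C8 from the open α-face; the D-fructose-derived ketone (bought) is taken to give the R,R sense at both alkenes, as the spiro model predicts for trisubstituted E-alkenes.

**Route**

Step 1
Reactants: 1 germacrone
Product: 2 (1R,4R,5R,10R)-1,10:4,5-diepoxygermacr-7(11)-en-8-one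
Conditions: Oxone (2KHSO5·KHSO4·K2SO4), commercial 1,2:4,5-di-O-isopropylidene-β-D-erythro-2,3-hexodiulo-2,6-pyranose (0.6 equiv), K2CO3, Bu4NHSO4, MeCN–CH2(OMe)2, aq. Na2B4O7/Na2EDTA buffer (pH 10.5), −10 to 0 °C
Reagents that add atoms: potassium peroxymonosulfate KHSO5, [K+].[O-]S(=O)(=O)OO (one oxygen atom per alkene, passed on through the dioxirane)
Why: Shi asymmetric epoxidation: KHSO5 turns the chiral ketone into a dioxirane that hands one oxygen atom to each alkene through a spiro transition state, the closest precedents being Shi epoxidation of acyclic trisubstituted E-alkenes and the peracid bis-epoxidation of germacrone. Each oxirane ring closes by concerted syn transfer of one oxygen atom across the C=C bond (a [2+1] addition, not a stepwise ring closure), so the E geometry becomes a trans-epoxide. Germacrone is achiral only because its enantiomeric crossed conformers interconvert, and each conformer exposes only the outer face of each ring alkene, so the catalyst sets the first pair of stereocentres by choosing which conformer it oxidises. The first oxirane then holds that conformer, and the second alkene is attacked on its outer face in the catalyst-matched sense, giving the like (R,R,R,R) diastereomer. The step needs chemoselectivity against C7=C11 and the ketone: conjugation to C8=O and tetrasubstitution make C7=C11 a poor partner for the electrophilic dioxirane, and the cold, buffered, short reaction limits Baeyer–Villiger oxidation and enolisation at C9.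

Step 2
Reactants: 2 (1R,4R,5R,10R)-1,10:4,5-diepoxygermacr-7(11)-en-8-one
Product: 3 (1R,4R,5R,8R,10R)-1,10:4,5-diepoxygermacr-7(11)-en-8-ol
Conditions: NaBH4, CeCl3·7H2O, MeOH, −40 °C
Reagents that add atoms: none
Why: Luche 1,2-reduction removes the enolisable ketone (C9–H lies next to the C10 oxirane) before any base is used; hydride is expected from the open α-face to give the 8R alcohol, but the C8 configuration does not matter because step 3 erases it.

Step 3
Reactants: 3 (1R,4R,5R,8R,10R)-1,10:4,5-diepoxygermacr-7(11)-en-8-ol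
Product: 6 (1R,4R,5R,10R,7E)-1,10:4,5-diepoxygermacra-7,11(13)-diene, via sulfenate ester 4 (not isolated), via C11 sulfoxide 5 (not isolated)
Conditions: 2,4-(O2N)2C6H3SCl, Et3N, ClCH2CH2Cl, 0 °C, then 60 °C
Reagents that add atoms: none
Why: Reich 1,4-dehydration of an allylic alcohol: O-sulfenylation, [2,3]-sigmatropic shift of the sulfenate to the tertiary C11 sulfoxide and thermal syn-elimination toward a methyl group (C7 has no hydrogen) give the conjugated diene, with C9 expected anti to C11 (ring-cis C7=C8) so that the diene can become s-cis; no stereocentre is formed.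

Step 4
Reactants: 6 (1R,4R,5R,10R,7E)-1,10:4,5-diepoxygermacra-7,11(13)-diene
Product: 8 (1R,4R,5R,8S,10R)-1,10:4,5-diepoxygermacr-7(11)-ene-8,13-diol, via endoperoxide 7 (not isolated)
Conditions: O2, hν (visible), 5,10,15,20-tetraphenylporphyrin (cat.), CH2Cl2, −78 °C; then Zn, AcOH, 0 °C
Reagents that add atoms: dioxygen, O=O (as singlet oxygen)
Why: Singlet-oxygen [4+2] cycloaddition to the s-cis diene followed by reductive O–O cleavage is the standard route to a (Z)-2-ene-1,4-diol; the dioxine ring forces the new CH2–O carbon cis to C8, which defines it as C13 and leaves the remaining methyl as C12, and C8 is set as S by addition to the α-face, anti to the β-methyl C14 on C10 (as angular methyls steer singlet oxygen in steroidal dienes).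

Step 5
Reactants: 8 (1R,4R,5R,8S,10R)-1,10:4,5-diepoxygermacr-7(11)-ene-8,13-diol
Product: 9 (1R,4R,5R,8S,10R)-13-acetoxy-1,10:4,5-diepoxygermacr-7(11)-en-8-ol
Conditions: AcCl (1.05 equiv), 2,4,6-collidine, CH2Cl2, −78 °C
Reagents that add atoms: acetyl chloride, CC(Cl)=O
Why: Kinetic, chemoselective acetylation of the primary allylic hydroxyl over the hindered secondary C8 hydroxyl; no stereocentre is touched.

Step 6
Reactants: 10 2-methylprop-2-en-1-ol
Product: 11 (R)-(2-methyloxiran-2-yl)methanol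
Conditions: Ti(OiPr)4 (5 mol%), D-(−)-diisopropyl tartrate (6 mol%), t-BuOOH, 4 Å MS, CH2Cl2, −20 °C
Reagents that add atoms: tert-butyl hydroperoxide, CC(C)(C)OO
Why: Sharpless asymmetric epoxidation of a 2-substituted allylic alcohol, in which the D-(−)-tartrate ligand directs oxygen to the face that gives the R epoxy alcohol (this becomes S once the carbinol carbon is oxidised, a change of CIP priority only).

Step 7
Reactants: 11 (R)-(2-methyloxiran-2-yl)methanol
Product: 12 (S)-2-methyloxirane-2-carboxylic acid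
Conditions: 2,2,6,6-tetramethylpiperidin-1-oxyl (cat.), PhI(OAc)2 (2.2 equiv), MeCN–H2O, 0 °C to rt
Reagents that add atoms: water, O
Why: Nitroxyl-catalysed oxidation of the primary alcohol through the aldehyde hydrate to the acid leaves the oxirane and the quaternary stereocentre untouched.

Step 8
Reactants: 9 (1R,4R,5R,8S,10R)-13-acetoxy-1,10:4,5-diepoxygermacr-7(11)-en-8-ol; 12 (S)-2-methyloxirane-2-carboxylic acid
Product: 13 (1R,4R,5R,8S,10R)-13-acetoxy-1,10:4,5-diepoxygermacr-7(11)-en-8-yl (2S)-2-methyloxirane-2-carboxylate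
Conditions: 12, 2,4,6-Cl3C6H2COCl, Et3N, toluene, 0 °C; then 9, 4-(dimethylamino)pyridine, 0 °C to rt
Reagents that add atoms: none
Why: Yamaguchi esterification through the mixed anhydride suits a hindered secondary allylic alcohol and an α-quaternary acid, proceeds with retention at C8, and is run cold to limit acetyl migration from O13.

Step 9
Reactants: 13 (1R,4R,5R,8S,10R)-13-acetoxy-1,10:4,5-diepoxygermacr-7(11)-en-8-yl (2S)-2-methyloxirane-2-carboxylate
Product: 14 (1R,4R,5R,6S,8S,10R)-13-acetoxy-1,10:4,5-diepoxy-6-hydroxygermacr-7(11)-en-8-yl (2S)-2-methyloxirane-2-carboxylate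
Conditions: SeO2 (0.5 equiv), t-BuOOH (3 equiv), CH2Cl2, rt
Reagents that add atoms: SeO2, O=[Se]=O (transfers the oxygen); tert-butyl hydroperoxide, CC(C)(C)OO (re-oxidant and ultimate oxygen source)
Why: Riley allylic hydroxylation (ene reaction at C7=C11, then [2,3]-shift of the allylseleninic acid) prefers the ring methylene C6 over the methyl C12 and leaves the acyloxy-bearing C8–H and C13–H2 alone; oxygen should arrive from the α-face (6S), but neither the C6 configuration nor a leak to C12 matters because step 10 converges on one diene.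

Step 10
Reactants: 14 (1R,4R,5R,6S,8S,10R)-13-acetoxy-1,10:4,5-diepoxy-6-hydroxygermacr-7(11)-en-8-yl (2S)-2-methyloxirane-2-carboxylate
Product: 17 (1R,4R,5R,8S,10R,6Z)-13-acetoxy-1,10:4,5-diepoxygermacra-6,11(12)-dien-8-yl (2S)-2-methyloxirane-2-carboxylate, via sulfenate ester 15 (not isolated), via C11 sulfoxide 16 (not isolated)
Conditions: 2,4-(O2N)2C6H3SCl, Et3N, ClCH2CH2Cl, 0 °C; amine salt filtered off; then 50–60 °C
Reagents that add atoms: none
Why: Second Reich 1,4-dehydration (sulfenate, [2,3]-shift to the C11 sulfoxide, syn-elimination), in which the elimination goes toward the C12 methyl and not toward the acetoxy-bearing C13 because sulfoxide eliminations avoid oxygenated β-carbons; the C6 stereocentre is erased and none is formed.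

Step 11
Reactants: 17 (1R,4R,5R,8S,10R,6Z)-13-acetoxy-1,10:4,5-diepoxygermacra-6,11(12)-dien-8-yl (2S)-2-methyloxirane-2-carboxylate
Product: 19 (1R,4R,5R,6S,8S,10R)-13-acetoxy-1,10:4,5-diepoxy-6,12-dihydroxygermacr-7(11)-en-8-yl (2S)-2-methyloxirane-2-carboxylate, via endoperoxide 18 (not isolated)
Conditions: O2, hν (visible), 5,10,15,20-tetraphenylporphyrin (cat.), CH2Cl2, −78 °C; then Zn, AcOH, 0 °C; used crude at once
Reagents that add atoms: dioxygen, O=O (as singlet oxygen)
Why: Singlet-oxygen [4+2] cycloaddition and reductive O–O cleavage as in step 4 tie the new C12 oxygen cis to C6 and set C6 as S by addition to the α-face, anti to the β-methyl C15 on C4; the diol is not stored, to avoid acetyl migration from O13 to O12.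

Step 12
Reactants: 19 (1R,4R,5R,6S,8S,10R)-13-acetoxy-1,10:4,5-diepoxy-6,12-dihydroxygermacr-7(11)-en-8-yl (2S)-2-methyloxirane-2-carboxylate
Product: 22 (1R,4R,5R,6S,8S,10R)-13-acetoxy-1,10:4,5-diepoxy-8-[(2S)-2-methyloxirane-2-carbonyloxy]germacr-7(11)-en-12,6-olide, via hydroxy aldehyde 20 (not isolated), via lactol 21 (not isolated)
Conditions: 2,2,6,6-tetramethylpiperidin-1-oxyl (cat.), PhI(OAc)2 (2.5 equiv), CH2Cl2, rt
Reagents that add atoms: none
Why: Nitroxyl-catalysed oxidative lactonisation of a (Z)-2-ene-1,4-diol: the primary allylic alcohol is oxidised first, the cis hydroxy aldehyde closes to the lactol and this is oxidised to the butenolide under non-basic conditions that avoid deprotonation at C6 next to the C5 oxirane; no stereocentre changes.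

**Compound list**

1 | germacrone | CC(C)=C1C/C=C(C)/CC/C=C(C)/CC1=O | starting material
2 | (1R,4R,5R,10R)-1,10:4,5-diepoxygermacr-7(11)-en-8-one | CC(C)=C1C[C@H]2O[C@]2(C)CC[C@H]2O[C@]2(C)CC1=O | intermediate
3 | (1R,4R,5R,8R,10R)-1,10:4,5-diepoxygermacr-7(11)-en-8-ol (8R expected; the C8 configuration is erased in step 3) | CC(C)=C1C[C@H]2O[C@]2(C)CC[C@H]2O[C@]2(C)C[C@H]1O | intermediate
4 | 8-O-(2,4-dinitrophenylsulfanyl) derivative of 3 (allylic sulfenate ester) | CC(C)=C1C[C@H]2O[C@]2(C)CC[C@H]2O[C@]2(C)C[C@H]1OSc1ccc(cc1[N+](=O)[O-])[N+](=O)[O-] | intermediate (not isolated)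
5 | (1R,4R,5R,10R,7E)-11-(2,4-dinitrophenylsulfinyl)-1,10:4,5-diepoxygermacr-7-ene (sulfur configuration undefined) | CC(C)(S(=O)c1ccc(cc1[N+](=O)[O-])[N+](=O)[O-])/C1=C/C[C@@]2(C)O[C@@H]2CC[C@@]2(C)O[C@@H]2C1 | intermediate (not isolated)
6 | (1R,4R,5R,10R,7E)-1,10:4,5-diepoxygermacra-7,11(13)-diene (ring carbons C6 and C9 cis) | C=C(C)/C1=C/C[C@@]2(C)O[C@@H]2CC[C@@]2(C)O[C@@H]2C1 | intermediate
7 | (1R,4R,5R,8S,10R)-8,13-epidioxy-1,10:4,5-diepoxygermacr-7(11)-ene | CC1=C2C[C@H]3O[C@]3(C)CC[C@H]3O[C@]3(C)C[C@@H]2OOC1 | intermediate (not isolated)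
8 | (1R,4R,5R,8S,10R)-1,10:4,5-diepoxygermacr-7(11)-ene-8,13-diol (C13 cis to C8) | C/C(CO)=C1\C[C@H]2O[C@]2(C)CC[C@H]2O[C@]2(C)C[C@@H]1O | intermediate
9 | (1R,4R,5R,8S,10R)-13-acetoxy-1,10:4,5-diepoxygermacr-7(11)-en-8-ol | C/C(COC(C)=O)=C1\C[C@H]2O[C@]2(C)CC[C@H]2O[C@]2(C)C[C@@H]1O | intermediate
10 | 2-methylprop-2-en-1-ol | C=C(C)CO | starting material
11 | (R)-(2-methyloxiran-2-yl)methanol | OC[C@]1(C)CO1 | intermediate
12 | (S)-2-methyloxirane-2-carboxylic acid | OC(=O)[C@]1(C)CO1 | intermediate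
13 | (1R,4R,5R,8S,10R)-13-acetoxy-1,10:4,5-diepoxygermacr-7(11)-en-8-yl (2S)-2-methyloxirane-2-carboxylate | C/C(COC(C)=O)=C1\C[C@H]2O[C@]2(C)CC[C@H]2O[C@]2(C)C[C@@H]1OC(=O)[C@]1(C)CO1 | intermediate
14 | 6S-hydroxy derivative of 13 (6S expected; the C6 configuration is erased in step 10) | C/C(COC(C)=O)=C1\[C@H](O)[C@H]2O[C@]2(C)CC[C@H]2O[C@]2(C)C[C@@H]1OC(=O)[C@]1(C)CO1 | intermediate
15 | 6-O-(2,4-dinitrophenylsulfanyl) derivative of 14 (allylic sulfenate ester) | C/C(COC(C)=O)=C1\[C@H](OSc2ccc(cc2[N+](=O)[O-])[N+](=O)[O-])[C@H]2O[C@]2(C)CC[C@H]2O[C@]2(C)C[C@@H]1OC(=O)[C@]1(C)CO1 | intermediate (not isolated)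
16 | 13-acetoxy-11-(2,4-dinitrophenylsulfinyl)-1,10:4,5-diepoxygermacr-6-en-8-yl (2S)-2-methyloxirane-2-carboxylate (C11 and sulfur undefined) | CC(COC(C)=O)(S(=O)c1ccc(cc1[N+](=O)[O-])[N+](=O)[O-])/C1=C/[C@H]2O[C@]2(C)CC[C@H]2O[C@]2(C)C[C@@H]1OC(=O)[C@]1(C)CO1 | intermediate (not isolated)
17 | (1R,4R,5R,8S,10R,6Z)-13-acetoxy-1,10:4,5-diepoxygermacra-6,11(12)-dien-8-yl (2S)-2-methyloxirane-2-carboxylate (ring carbons C5 and C8 cis) | C=C(COC(C)=O)/C1=C/[C@H]2O[C@]2(C)CC[C@H]2O[C@]2(C)C[C@@H]1OC(=O)[C@]1(C)CO1 | intermediate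
18 | (1R,4R,5R,6S,8S,10R)-13-acetoxy-6,12-epidioxy-1,10:4,5-diepoxygermacr-7(11)-en-8-yl (2S)-2-methyloxirane-2-carboxylate | CC(=O)OCC1=C2[C@@H](OC(=O)[C@]3(C)CO3)C[C@@]3(C)O[C@@H]3CC[C@@]3(C)O[C@@H]3[C@H]2OOC1 | intermediate (not isolated)
19 | (1R,4R,5R,6S,8S,10R)-13-acetoxy-1,10:4,5-diepoxy-6,12-dihydroxygermacr-7(11)-en-8-yl (2S)-2-methyloxirane-2-carboxylate (C12 cis to C6) | CC(=O)OC/C(CO)=C1\[C@@H](OC(=O)[C@]2(C)CO2)C[C@@]2(C)O[C@@H]2CC[C@@]2(C)O[C@@H]2[C@H]1O | intermediate
20 | 12-aldehyde of 19 (6-hydroxy-12-oxo compound) | CC(=O)OC/C(C=O)=C1\[C@@H](OC(=O)[C@]2(C)CO2)C[C@@]2(C)O[C@@H]2CC[C@@]2(C)O[C@@H]2[C@H]1O | intermediate (not isolated)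
21 | 12-hydroxy-6,12-epoxy lactol of 20 (C12 undefined) | CC(=O)OCC1=C2[C@@H](OC(=O)[C@]3(C)CO3)C[C@@]3(C)O[C@@H]3CC[C@@]3(C)O[C@@H]3[C@H]2OC1O | intermediate (not isolated)
22 | (1R,4R,5R,6S,8S,10R)-13-acetoxy-1,10:4,5-diepoxy-8-[(2S)-2-methyloxirane-2-carbonyloxy]germacr-7(11)-en-12,6-olide | CC(=O)OCC1=C2[C@@H](OC(=O)[C@]3(C)CO3)C[C@@]3(C)O[C@@H]3CC[C@@]3(C)O[C@@H]3[C@H]2OC1=O | target

**Step count and risks**

Total step count: 12. Longest linear sequence: 10 steps (1–5 and 8–12); steps 6 and 7 make the side-chain acid.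

Steps most likely to fail:

Step 1. The catalyst may discriminate poorly between the two interconverting crossed conformers (low enantioselectivity), the second epoxidation may be mismatched, or base may enolise toward C9 and open the C10 oxirane. Fallback, from 1 back to 3: buffered mCPBA (NaHCO3, CH2Cl2, 0 °C) bis-epoxidises germacrone on the outer faces to the racemic like-diepoxide F1. Reduction of the racemate with (S)-2-methyl-CBS-oxazaborolidine and BH3·SMe2 (toluene, −40 °C) then places an 8R hydroxyl on both ring enantiomers under reagent control. This turns them into diastereomers: compound 3 and the all-S-ring alcohol F2, which is removed by chromatography. Compound 3 re-enters at step 3.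

Step 9. The ene step may stall because two allylic acyloxy groups make C7=C11 electron-poor, and long contact with selenous acid may open the oxiranes. Fallback, from 13 back to 17, replacing steps 9 and 10: singlet oxygen (O2, hν, 5,10,15,20-tetraphenylporphyrin, CH2Cl2, −40 °C) is far more reactive toward tetrasubstituted alkenes. It undergoes the ene reaction with the only free allylic hydrogens (C6–H2, C12–H3) to give the tertiary hydroperoxide F3 (OOH on C11, C6=C7) and the tertiary hydroperoxide F4 (OOH on C7, C11=C12). PPh3 reduces them to the tertiary alcohol F5 and the tertiary alcohol F6. Dehydration with methyl N-(triethylammoniosulfonyl)carbamate (Burgess reagent, benzene, 50 °C), away from the acyloxy-bearing carbons, takes both to diene 17.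

Step 11. Facial selectivity of the cycloaddition at C6 may be poor or reversed, because the α-oriented C8 ester may screen the α-face of the diene; ene reaction may also compete. Fallback, from 17 back to 19: if oxygen adds to the β-face, the same two operations give the epimeric endoperoxide F7 (not isolated) and the 6R diol F8. TBSCl/imidazole silylates the primary C12 hydroxyl to the silyl ether F9, and Dess–Martin periodinane oxidises the C6 hydroxyl to the enone F10. NaBH4/CeCl3·7H2O at −78 °C then delivers hydride from the face that oxygen had used, which gives the opposite, 6S, carbinol F11. Bu4NF buffered with AcOH removes the silyl group and returns diol 19.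

Further compounds
F1 | step 1 | racemic (1R*,4R*,5R*,10R*)-1,10:4,5-diepoxygermacr-7(11)-en-8-one (2 plus its enantiomer; the SMILES shows the 1S,4S,5S,10S enantiomer) | CC(C)=C1C[C@@H]2O[C@@]2(C)CC[C@@H]2O[C@@]2(C)CC1=O
F2 | step 1 | (1S,4S,5S,8R,10S)-1,10:4,5-diepoxygermacr-7(11)-en-8-ol | CC(C)=C1C[C@@H]2O[C@@]2(C)CC[C@@H]2O[C@@]2(C)C[C@H]1O
F3 | step 9 | 13-acetoxy-11-hydroperoxy-1,10:4,5-diepoxygermacr-6-en-8-yl (2S)-2-methyloxirane-2-carboxylate (C11 undefined) | CC(COC(C)=O)(OO)C1=C[C@H]2O[C@]2(C)CC[C@H]2O[C@]2(C)C[C@@H]1OC(=O)[C@]1(C)CO1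
F4 | step 9 | 13-acetoxy-7-hydroperoxy-1,10:4,5-diepoxygermacr-11(12)-en-8-yl (2S)-2-methyloxirane-2-carboxylate (C7 undefined) | C=C(COC(C)=O)C1(OO)C[C@H]2O[C@]2(C)CC[C@H]2O[C@]2(C)C[C@@H]1OC(=O)[C@]1(C)CO1
F5 | step 9 | 13-acetoxy-11-hydroxy-1,10:4,5-diepoxygermacr-6-en-8-yl (2S)-2-methyloxirane-2-carboxylate (C11 undefined) | CC(COC(C)=O)(O)C1=C[C@H]2O[C@]2(C)CC[C@H]2O[C@]2(C)C[C@@H]1OC(=O)[C@]1(C)CO1
F6 | step 9 | 13-acetoxy-7-hydroxy-1,10:4,5-diepoxygermacr-11(12)-en-8-yl (2S)-2-methyloxirane-2-carboxylate (C7 undefined) | C=C(COC(C)=O)C1(O)C[C@H]2O[C@]2(C)CC[C@H]2O[C@]2(C)C[C@@H]1OC(=O)[C@]1(C)CO1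
F7 | step 11 | C6 epimer (6R) of endoperoxide 18 | CC(=O)OCC1=C2[C@@H](OC(=O)[C@]3(C)CO3)C[C@@]3(C)O[C@@H]3CC[C@@]3(C)O[C@@H]3[C@@H]2OOC1
F8 | step 11 | C6 epimer (6R) of diol 19 | CC(=O)OC/C(CO)=C1\[C@@H](OC(=O)[C@]2(C)CO2)C[C@@]2(C)O[C@@H]2CC[C@@]2(C)O[C@@H]2[C@@H]1O
F9 | step 11 | 12-O-tert-butyldimethylsilyl ether of F8 | CC(=O)OC/C(CO[Si](C)(C)C(C)(C)C)=C1\[C@@H](OC(=O)[C@]2(C)CO2)C[C@@]2(C)O[C@@H]2CC[C@@]2(C)O[C@@H]2[C@@H]1O
F10 | step 11 | 6-oxo compound from F9 (13-acetoxy-12-silyloxy-1,10:4,5-diepoxy-6-oxogermacr-7(11)-en-8-yl ester) | CC(=O)OC/C(CO[Si](C)(C)C(C)(C)C)=C1\[C@@H](OC(=O)[C@]2(C)CO2)C[C@@]2(C)O[C@@H]2CC[C@@]2(C)O[C@@H]2C1=O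
F11 | step 11 | 12-O-tert-butyldimethylsilyl ether of diol 19 (6S) | CC(=O)OC/C(CO[Si](C)(C)C(C)(C)C)=C1\[C@@H](OC(=O)[C@]2(C)CO2)C[C@@]2(C)O[C@@H]2CC[C@@]2(C)O[C@@H]2[C@H]1O
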